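I began from an impossibility: the 0.250 M of reagent in either flask cannot convert the 0.400 M of substrates charged beside it, so reagent is the limiting reagent, and what is asked turns on how it is shared and on how far the target has gone over into its isomer.

- Saturday's: starting material 0.10 M; reagent 0.250 M; second substrate 0.100 M; third substrate 0.200 M; protic impurity 5.00 mM; temperature 5 °C; time 12 min
- Monday's: starting material 0.10 M; reagent 0.250 M; second substrate 0.100 M; third substrate 0.200 M; protic impurity 5.00 mM; temperature 15 °C; time 12 min

    target → over-reaction product (k1 = 4.19 × 10⁻⁴ min⁻¹, Ea1 = 88.0 kJ mol⁻¹)
    starting material + protic impurity → quenched substrate (k2 = 565 L mol⁻¹ min⁻¹, Ea2 = 42.0 kJ mol⁻¹)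
    starting material + reagent → target (k3 = 0.595 L mol⁻¹ min⁻¹, Ea3 = 68.0 kJ mol⁻¹)
    target ⇌ isomer of the product (K4 = 23.2, k4 = 0.0857 min⁻¹, Ea4 = 80.0 kJ mol⁻¹, ΔH4 = −16.0 kJ mol⁻¹)
    third substrate + reagent → third product (k5 = 0.417 L mol⁻¹ min⁻¹, Ea5 = 64.0 kJ mol⁻¹)
    second substrate + reagent → second product (k6 = 0.251 L mol⁻¹ min⁻¹, Ea6 = 54.0 kJ mol⁻¹)
    (constants at 5 °C)

- which of these there is most of at the end, counted by the starting material in it, Saturday's (target / isomer of the product / starting material)
- which of these there is most of at the end, counted by the starting material in it, Monday's (target / isomer of the product / starting material)
- the largest of these amounts at the end, in percent of the starting material charged, Saturday's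
- the largest of these amounts at the end, in percent of the starting material charged, Monday's

- constants are those at 5 °C; use the activation energies and enthalpies for any other temperature

I turned the constants into times at the charged amounts. On Saturday's flask the protic impurity takes starting material with a half-life of 0.25 min, far shorter than the 12 min allowed. I doubted that it would get its full share until I set the reagent against it: at the start the reagent's rate on starting material is 0.0527 of the impurity's, so the impurity claims 5.00 % of the starting material. The reagent then gives the starting material a pseudo-first-order half-life of 4.66 min, which promises little left at the end, but that holds the reagent at its charge, and the substrates together consume it at 0.165 min⁻¹, a half-life of about the same length. Letting the reagent decay at that rate, I found 43.7 % of the starting material left on Saturday's and 51.3 % turned into target and isomer together; this left too much starting material, I suspected, since the decay slows as the substrates fall.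

The division of that product was the real question. On Monday's flask the relaxation half-life 2.31 min, the time in which target and isomer together shrink their distance from equilibrium by a factor of 2, both directions counted, stands against 7.75 min on Saturday's. Product forms throughout the run, so I gave it a typical age of 6.00 min, though I knew early product is older. On Saturday's that made 20.4 % isomer and 30.9 % target, both less than the starting material. On Monday's, even at Saturday's conversion, the relaxed part gave about 42.8 % isomer, level with my starting material. There my reckoning stopped, without a figure for Monday's.

The forecast, built on an “integrated reagent exposure”, named starting material at 38 % for Saturday's, which is lower than my figure, and isomer of the product at 62.5 % for Monday's.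

The simulation gave starting material at 38.0 % on Saturday's, with target at 29.8 % and isomer at 27.1 %, and isomer of the product at 61.9 % on Monday's, with starting material at 23.0 %.

Temperature is the main reason for Monday's lead: the isomer stands at 61.9 % there and at 27.1 % without the warming, and the time holds 5.19 relaxation half-lives on Monday's against 1.55 on Saturday's. The same 2.31 min serves a neighbouring flask, Monday's with 0.15 M of reagent, where isomer over target is 6.55 against 6.36 on Monday's. The lead changes hands in that neighbouring flask all the same, with starting material at 46.4 % above the isomer's 41.9 %.

(The numbers belong to no real substance.)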